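**Retrosynthetic overview**
- The cyclobutane (bonds C1–C8 and C6–C7 of the 2-oxabicyclo[4.2.0]octenone) and both six-membered lactones are disconnected in one operation, back to two molecules of one acyclic δ-keto-β-methoxy enoate.
- Ring order in that operation: two enol lactonizations give two 2-pyranones; then a head-to-tail [2+2] inside a chiral phosphoric-acid-clipped pair closes the cyclobutane, turns one pyranone into the fused dihydropyranone and sets all four stereocentres.
- The keto ester comes from γ-acylation of the silyl dienolate of methyl (E)-3-methoxybut-2-enoate with O-silyl p-coumaroyl chloride.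
- The acid chloride comes from p-coumaric acid.

The sense of induction of the phosphoric acid template cannot be predicted with certainty; it is to be established on the first run.

**Step 1**
Reactants: 1 (E)-3-(4-hydroxyphenyl)prop-2-enoic acid (p-coumaric acid)
Product: 3 (E)-3-[4-(tert-butyldimethylsilyloxy)phenyl]prop-2-enoyl chloride, via bis-silyl ester 2 (not isolated)
Conditions: tBuMe2SiCl (2.2 equiv), imidazole, HCONMe2, 23 °C; then (COCl)2, HCONMe2 (cat.), CH2Cl2, 0 → 23 °C, evaporate
Reagents that add atoms: tert-butyldimethylsilyl chloride CC(C)(C)[Si](C)(C)Cl; oxalyl chloride O=C(Cl)C(=O)Cl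
Why: Both OH groups are silylated and the silyl ester is then exchanged for the acyl chloride under neutral conditions by the Vilsmeier reagent from oxalyl chloride and formamide (silyl ester to acid chloride conversion), which leaves the aryl silyl ether and the E-alkene untouched; no stereocentre is formed.

**Step 2**
Reactants: 4 methyl (E)-3-methoxybut-2-enoate; 3 (E)-3-[4-(tert-butyldimethylsilyloxy)phenyl]prop-2-enoyl chloride
Product: 8 methyl (2E,6E)-7-(4-hydroxyphenyl)-3-methoxy-5-oxohepta-2,6-dienoate, via lithium dienolate 5 (not isolated), via silyl dienol ether 6 (not isolated), via silyl-protected keto ester 7 (not isolated)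
Conditions: LiN(iPr)2, THF, −78 °C; Me3SiCl; evaporate, CH2Cl2; 3, −78 → 0 °C; then KHF2, MeOH, 0 → 20 °C
Reagents that add atoms: none
Why: γ-Deprotonation and O-silylation give the 1-methoxy-1-silyloxy diene, whose terminal carbon is its nucleophilic site, so the acid chloride is attacked there in a 1,2-sense (vinylogous Mukaiyama-type acylation) to give the (2E) keto ester, and KHF2 then removes only the aryl silyl ether without base so that the chain does not cyclise; no stereocentre is formed.

**Step 3**
Reactants: 8 methyl (2E,6E)-7-(4-hydroxyphenyl)-3-methoxy-5-oxohepta-2,6-dienoate (two molecules)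
Product: 10 (1R,6S,7S,8S)-7-(4-hydroxyphenyl)-1-[(E)-2-(4-hydroxyphenyl)ethenyl]-5-methoxy-8-(4-methoxy-2-oxo-2H-pyran-6-yl)-2-oxabicyclo[4.2.0]oct-4-en-3-one, via pyranone monomer 9 (not isolated)
Conditions: 3,3'-bis(2,4,6-triisopropylphenyl)-1,1'-binaphthalene-2,2'-diyl hydrogen phosphate (1.0 equiv, recovered; one enantiomer, chosen for the (1R,6S,7S,8S) product), 5 Å molecular sieves, PhMe, 80 °C; then PhMe/CH2Cl2 (0.1 M), −40 °C, 385 nm LED, argon
Reagents that add atoms: none
Why: Proposed new method: the phosphoric acid first catalyses the 6-exo enol lactonization of each keto ester (MeOH is taken up by the sieves) and then clips two pyranones head to tail through ArO–H···O=P and P–OH···O=C(lactone) hydrogen bonds, so that the 5,6-bond of the carbonyl-bound pyranone stacks on the styryl bond of the phenol-bound one; excitation of this pair gives a suprafacial [2+2] that fixes the cis ring fusion, keeps aryl and pyranonyl trans (E-alkene retained), puts the aryl group on the lactone face and the pyranonyl group beside the styryl arm, and the binaphthyl pocket selects one stacking face to set C1, C6, C7 and C8 as R, S, S and S; the closest known reaction types are the acid-catalysed cyclization of δ-keto-β-methoxy enoates to 4-methoxy-2-pyranones, the head-to-tail photodimerization of 6-styryl-2-pyranones and chiral Brønsted-acid-controlled [2+2] photocycloadditions.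

**Compound list**
1 | (E)-3-(4-hydroxyphenyl)prop-2-enoic acid | O=C(O)/C=C/c1ccc(O)cc1 | starting material
2 | tert-butyldimethylsilyl (E)-3-[4-(tert-butyldimethylsilyloxy)phenyl]prop-2-enoate | CC(C)(C)[Si](C)(C)OC(=O)/C=C/c1ccc(O[Si](C)(C)C(C)(C)C)cc1 | intermediate
3 | (E)-3-[4-(tert-butyldimethylsilyloxy)phenyl]prop-2-enoyl chloride | O=C(Cl)/C=C/c1ccc(O[Si](C)(C)C(C)(C)C)cc1 | intermediate
4 | methyl (E)-3-methoxybut-2-enoate | COC(=O)/C=C(\C)OC | starting material
5 | lithium (1Z)-1,3-dimethoxybuta-1,3-dien-1-olate | C=C(OC)/C=C(\OC)[O-].[Li+] | intermediate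
6 | [(1E)-1,3-dimethoxybuta-1,3-dien-1-yl]oxy(trimethyl)silane | C=C(OC)/C=C(\OC)O[Si](C)(C)C | intermediate
7 | methyl (2E,6E)-7-[4-(tert-butyldimethylsilyloxy)phenyl]-3-methoxy-5-oxohepta-2,6-dienoate | COC(=O)/C=C(/OC)CC(=O)/C=C/c1ccc(O[Si](C)(C)C(C)(C)C)cc1 | intermediate
8 | methyl (2E,6E)-7-(4-hydroxyphenyl)-3-methoxy-5-oxohepta-2,6-dienoate | COC(=O)/C=C(/OC)CC(=O)/C=C/c1ccc(O)cc1 | intermediate
9 | 6-[(E)-2-(4-hydroxyphenyl)ethenyl]-4-methoxy-2H-pyran-2-one | COc1cc(/C=C/c2ccc(O)cc2)oc(=O)c1 | intermediate
10 | (1R,6S,7S,8S)-7-(4-hydroxyphenyl)-1-[(E)-2-(4-hydroxyphenyl)ethenyl]-5-methoxy-8-(4-methoxy-2-oxo-2H-pyran-6-yl)-2-oxabicyclo[4.2.0]oct-4-en-3-one | COC1=CC(=O)O[C@]2(/C=C/c3ccc(O)cc3)[C@H]1[C@H](c1ccc(O)cc1)[C@H]2c1cc(OC)cc(=O)o1 | target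

**Total step count:** 3. **Longest linear sequence:** 3 (1 → 3 → 8 → 10).

**Steps most likely to fail, with fallbacks**

Highest risk is the one-pot lactonization and templated photodimerization (step 3). The styryl bond can isomerise, the aligned 7,8/7',8' head-to-tail dimer can compete with the wanted 5,6/7',8' dimer, and the template may give low enantioselectivity. The fallback sets out from 8 and comes back at 10. It separates ring closure from dimerization and gives up template control. Compound 8 is cyclised with 1,8-diazabicyclo[5.4.0]undec-7-ene (cat.) in PhMe at 60 °C and 9 is isolated. A microcrystalline film of 9 is irradiated at 365 nm, where E/Z isomerization is shut down and the packing decides the stacking. The head-to-tail dimer is then obtained as the racemate, that is 10 together with its mirror image, the (1S,6R,7R,8R) enantiomer of the target F1. Compound 10 is separated from F1 by preparative chromatography on a chiral stationary phase (amylose tris(3,5-dimethylphenylcarbamate), supercritical CO2/MeOH).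

Second is the γ-acylation and desilylation (step 2). The diene may be acylated at the α-carbon or on oxygen, and the keto ester may lactonise early. The fallback sets out from 3 and comes back at 9, using dianion chemistry instead of the silyl dienolate. The dianion of methyl acetoacetate (NaH, then n-BuLi, THF, −78 °C) is acylated with 3 to give methyl (E)-7-[4-(tert-butyldimethylsilyloxy)phenyl]-3,5-dioxohept-6-enoate F2. Cyclization with 1,8-diazabicyclo[5.4.0]undec-7-ene in refluxing PhMe gives 6-[(E)-2-[4-(tert-butyldimethylsilyloxy)phenyl]ethenyl]-4-hydroxy-2H-pyran-2-one F3. O-Methylation (Me2SO4, K2CO3, acetone) gives 6-[(E)-2-[4-(tert-butyldimethylsilyloxy)phenyl]ethenyl]-4-methoxy-2H-pyran-2-one F4. KHF2 in MeOH then gives 9, which is loaded on the phosphoric acid and irradiated as in the second half of step 3.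

Third is the acid chloride formation (step 1). The aryl silyl ether may be lost, or the cinnamoyl chloride may oligomerise. The fallback sets out from 4 and comes back at 9, and needs no cinnamoyl donor and no phenol protection. Silyl dienol ether 6, made from 4 as in step 2, is acetylated with acetyl chloride to give methyl (2E)-3-methoxy-5-oxohex-2-enoate F5. Cyclization with 1,8-diazabicyclo[5.4.0]undec-7-ene (cat.) gives 4-methoxy-6-methyl-2H-pyran-2-one F6, which is also sold. Aldol condensation of its vinylogous methyl group with 4-hydroxybenzaldehyde (Mg(OMe)2, MeOH, reflux) gives 9, which then goes into the templated irradiation.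

**Further compounds**
F1 | step 3 | (1S,6R,7R,8R)-7-(4-hydroxyphenyl)-1-[(E)-2-(4-hydroxyphenyl)ethenyl]-5-methoxy-8-(4-methoxy-2-oxo-2H-pyran-6-yl)-2-oxabicyclo[4.2.0]oct-4-en-3-one | COC1=CC(=O)O[C@@]2(/C=C/c3ccc(O)cc3)[C@@H]1[C@@H](c1ccc(O)cc1)[C@@H]2c1cc(OC)cc(=O)o1
F2 | step 2 | methyl (E)-7-[4-(tert-butyldimethylsilyloxy)phenyl]-3,5-dioxohept-6-enoate | COC(=O)CC(=O)CC(=O)/C=C/c1ccc(O[Si](C)(C)C(C)(C)C)cc1
F3 | step 2 | 6-[(E)-2-[4-(tert-butyldimethylsilyloxy)phenyl]ethenyl]-4-hydroxy-2H-pyran-2-one | O=c1cc(O)cc(/C=C/c2ccc(O[Si](C)(C)C(C)(C)C)cc2)o1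
F4 | step 2 | 6-[(E)-2-[4-(tert-butyldimethylsilyloxy)phenyl]ethenyl]-4-methoxy-2H-pyran-2-one | COc1cc(/C=C/c2ccc(O[Si](C)(C)C(C)(C)C)cc2)oc(=O)c1
F5 | step 1 | methyl (2E)-3-methoxy-5-oxohex-2-enoate | COC(=O)/C=C(/OC)CC(C)=O
F6 | step 1 | 4-methoxy-6-methyl-2H-pyran-2-one | COc1cc(C)oc(=O)c1
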